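**Retrosynthetic overview**

1. Target 15 ⇐ 14 (phenol O-debenzylation) ⇐ 13 (oxirane last, on the C8=C9 alkene, syn to the 6α-OH) ⇐ β-hydroxy ketone 11 by an Evans–Tishchenko reaction that reduces C6=O and places the aroyl group on the tertiary O4 in the same operation. Daucane numbering: C1 = CH3-bearing quaternary ring-fusion carbon, C2/C3 = cyclopentane CH2, C4 = isopropyl carbinol carbon, C5 = ring-fusion CH, C6 to C10 = the rest of the seven-membered ring.
2. 11 ⇐ achiral dienone 6 + 1-isopropylcyclopropanol 8 by a one-pot enantioselective [3+2] annulation: homoenolate conjugate addition makes C2–C1, aldol addition makes C5–C4, and the cyclopentane (ring A) closes onto the preformed seven-membered ring (ring B) with C1, C4 and C5 set.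
3. Enabling feature: the C4 oxygen of ring A is 1,3 to the C6 oxygen of ring B across C5, and the quaternary C1 is β to C6. At the ketone level C6=O makes C1 an enone β-carbon and C5 an enolate carbon, while C2–C3–C4(=O) is a ketone homoenolate, stored as a strained cyclopropanol whose C–C cleavage reverses the polarity of C2 (union of two ketone β-carbons).
4. 6 ⇐ 2,5-dimethylphenol 1 by silylation, Birch reduction, Simmons–Smith cyclopropanation of the silyl enol ether and FeCl3-mediated one-carbon ring expansion; 8 ⇐ methyl isobutyrate 7 by a Kulinkovich reaction.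
5. Ring order: ring B (seven-membered, step 4), ring A (cyclopentane, step 6), oxirane (step 8).

Key step: step 6

Remark: α denotes the face of the bicycle opposite to the C1 methyl group; the bicyclic compounds are named with the daucane numbering given above.
Assumption: the antipode of the chiral ligand in step 6 is the one that delivers the homoenolate to the enone face giving (1R); which antipode this is would be fixed by a short ligand screen.

**Route**

Step 1
Reactants: 1 2,5-dimethylphenol
Product: 2 tert-butyl(2,5-dimethylphenoxy)dimethylsilane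
Conditions: TBSCl (1.1 equiv), imidazole (2 equiv), DMF, 23 °C
Reagents that add atoms: tert-butyldimethylsilyl chloride, CC(C)(C)[Si](C)(C)Cl
Why: Imidazole-promoted silylation of a phenol should give an aryl silyl ether robust enough for dissolving-metal conditions.

Step 2
Reactants: 2 tert-butyl(2,5-dimethylphenoxy)dimethylsilane
Product: 3 tert-butyl[(2,5-dimethylcyclohexa-1,4-dien-1-yl)oxy]dimethylsilane
Conditions: Li (2.5 equiv), NH3 (l), THF, t-BuOH (2.5 equiv), −78 → −33 °C; solid NH4Cl
Reagents that add atoms: none
Why: Birch reduction of an aryl silyl ether protonates the two ring positions that carry neither oxygen nor methyl, so the silyloxy group and both methyl groups stay on sp2 carbons and the tetrasubstituted silyl enol ether is formed regiospecifically.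

Step 3
Reactants: 3 tert-butyl[(2,5-dimethylcyclohexa-1,4-dien-1-yl)oxy]dimethylsilane
Product: 4 racemic tert-butyl[(3,6-dimethylbicyclo[4.1.0]hept-3-en-1-yl)oxy]dimethylsilane
Conditions: Et2Zn (1.3 equiv), CH2I2 (1.3 equiv), CH2Cl2, 0 → 23 °C
Reagents that add atoms: diiodomethane, ICI
Why: In this Simmons–Smith cyclopropanation the electrophilic zinc carbenoid should react fastest at the electron-rich silyl enol ether and leave the trisubstituted alkene; the cis-fused cyclopropane is the only one possible and its stereocentres are erased in step 4.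

Step 4
Reactants: 4 racemic tert-butyl[(3,6-dimethylbicyclo[4.1.0]hept-3-en-1-yl)oxy]dimethylsilane
Product: 6 3,6-dimethylcyclohepta-2,5-dien-1-one, via β-chloro ketone 5 (not isolated)
Conditions: FeCl3 (2.2 equiv), DMF, 0 → 40 °C; then NaOAc (3 equiv), MeOH, 23 °C
Reagents that add atoms: none
Why: In this FeCl3-mediated oxidative ring expansion of a siloxycyclopropane, one-electron oxidation gives a cyclopropyloxy radical, β-scission of the internal bond gives the ring-expanded tertiary β-keto radical, chlorine transfer gives 5, and mild E1cB loss of HCl gives the conjugated enone while the skipped alkene stays in place.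

Step 5
Reactants: 7 methyl 2-methylpropanoate
Product: 8 1-(propan-2-yl)cyclopropan-1-ol
Conditions: EtMgBr (2.2 equiv), Ti(OiPr)4 (10 mol%), Et2O, 23 °C; aq. NH4Cl
Reagents that add atoms: ethylmagnesium bromide, CC[Mg]Br
Why: In the Kulinkovich reaction the titanacyclopropane formed from EtMgBr and Ti(OiPr)4 acts as a 1,2-dicarbanion toward the ester and should give the 1-substituted cyclopropanol.

Step 6
Reactants: 6 3,6-dimethylcyclohepta-2,5-dien-1-one; 8 1-(propan-2-yl)cyclopropan-1-ol
Product: 11 (1R,4R,5R)-4-hydroxy-5αH-dauc-8-en-6-one (trans-fused; 4β-OH, 4α-isopropyl, 1β-CH3), via zinc bis(homoenolate) 9 (not isolated), via zinc enolate 10 (not isolated)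
Conditions: 8 (2.4 equiv), Et2Zn (1.2 equiv), toluene, 0 → 40 °C; then Cu(OTf)2 (5 mol%), chiral sulfonate-bearing imidazolinium salt (NHC precursor, 6 mol%), 6 (1.0 equiv), −20 → 25 °C, 24 h; aq. NH4Cl
Reagents that add atoms: none
Why: Proposed new method: cyclopropanol 8 and Et2Zn should give, by deprotonation and strain-releasing C–C cleavage, the zinc bis(homoenolate) 9, which transfers its alkyl group through an NHC-bound monovalent copper homoenolate to the enone β-carbon C1 (a polarity-reversed union of two ketone β-carbons, C2 and C1), and the zinc enolate 10, formed regiospecifically at C5, then adds to the pendant isopropyl ketone to give the zinc aldolate of 11. The closest known reaction types are the NHC–copper-catalysed enantioselective conjugate addition of dialkylzincs to 3-methylcycloalkenones that creates quaternary centres, the conjugate addition of cyclopropanol-derived zinc homoenolates to enones that gives 1,6-diketones, and conjugate addition–intramolecular aldol sequences of zinc enolates. Ring A closes by a 5-exo-trig (enolexo) aldol addition. C1 is set by the chiral ligand on copper, which discriminates the enantiotopic faces of the flat, achiral dienone; C4 is set relative to C5 by zinc chelation between the enolate oxygen and the ketone oxygen in a closed transition state, which puts the C4 oxygen cis to C6 and the isopropyl group on the side of H-5; the trans ring fusion at C5 is expected from thermodynamic control, because the tertiary zinc aldolate can revert by retro-aldol at 25 °C and the trans-fused chelate, with the isopropyl group remote from the angular methyl, should be the most stable diastereomer. The step needs 1,4-addition at C1 alone and no alkene migration: in 6 the C8=C9 alkene is skipped and not conjugated, hence inert to the soft copper nucleophile, the enolate arises only at C5 so that only the five-membered closure is open to it, and the ethyl-free, weakly basic bis(homoenolate) offers neither a competing alkyl group nor a base for isomerisation.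

Step 7
Reactants: 11 (1R,4R,5R)-4-hydroxy-5αH-dauc-8-en-6-one; 12 4-(benzyloxy)benzaldehyde
Product: 13 (1R,4R,5S,6S)-6-hydroxydauc-8-en-4-yl 4-(benzyloxy)benzoate (4β-aroyloxy, 6α-OH)
Conditions: 12 (4 equiv), SmI2 (30 mol%), THF, −10 °C; aq. NaHCO3 at −10 °C
Reagents that add atoms: none
Why: In this Evans–Tishchenko reaction, trivalent samarium (formed from SmI2 and the aldehyde) should bind the hemiacetal made at O4 and the C6 ketone, and the hemiacetal hydride is delivered through a six-membered transition state to the β-face of C6, which gives the 6α (6S) alcohol and leaves the acyl group on the hindered tertiary O4.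

Step 8
Reactants: 13 (1R,4R,5S,6S)-6-hydroxydauc-8-en-4-yl 4-(benzyloxy)benzoate
Product: 14 (1R,4R,5S,6S,8R,9S)-8,9-epoxy-6-hydroxydaucan-4-yl 4-(benzyloxy)benzoate (8α,9α-oxirane)
Conditions: mCPBA (1.2 equiv), NaHCO3, CH2Cl2, 0 °C
Reagents that add atoms: 3-chloroperoxybenzoic acid, OOC(=O)c1cccc(Cl)c1
Why: Peracid epoxidation of the only alkene should occur on the α-face, to which the peracid is guided by hydrogen bonding to the homoallylic 6α-OH and from which it is not blocked by the axial β-methyl at C1, giving the 8R,9S oxirane under buffered conditions that avoid acyl migration.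

Step 9
Reactants: 14 (1R,4R,5S,6S,8R,9S)-8,9-epoxy-6-hydroxydaucan-4-yl 4-(benzyloxy)benzoate
Product: 15 (1R,4R,5S,6S,8R,9S)-8,9-epoxy-6-hydroxydaucan-4-yl 4-hydroxybenzoate (CNP0264773.1)
Conditions: H2 (1 atm), 10% Pd/C, EtOAc, 23 °C
Reagents that add atoms: none
Why: Hydrogenolysis of the aryl benzyl ether under neutral conditions should free the phenol without touching the trialkyl oxirane or the esters and without a base that could move the acyl group from O4 to O6.

**Compound list**

1 | 2,5-dimethylphenol | Cc1ccc(C)c(O)c1 | starting material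
2 | tert-butyl(2,5-dimethylphenoxy)dimethylsilane | Cc1ccc(C)c(O[Si](C)(C)C(C)(C)C)c1 | intermediate
3 | tert-butyl[(2,5-dimethylcyclohexa-1,4-dien-1-yl)oxy]dimethylsilane | CC1=CCC(C)=C(O[Si](C)(C)C(C)(C)C)C1 | intermediate
4 | racemic tert-butyl[(3,6-dimethylbicyclo[4.1.0]hept-3-en-1-yl)oxy]dimethylsilane | CC1=CCC2(C)CC2(C1)O[Si](C)(C)C(C)(C)C | intermediate
5 | racemic 3-chloro-3,6-dimethylcyclohept-5-en-1-one | CC1=CCC(C)(Cl)CC(=O)C1 | intermediate
6 | 3,6-dimethylcyclohepta-2,5-dien-1-one | CC1=CCC(C)=CC(=O)C1 | intermediate
7 | methyl 2-methylpropanoate (methyl isobutyrate) | COC(=O)C(C)C | starting material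
8 | 1-(propan-2-yl)cyclopropan-1-ol | CC(C)C1(O)CC1 | intermediate
9 | bis(4-methyl-3-oxopentyl)zinc (zinc bis(homoenolate)) | CC(C)C(=O)CC[Zn]CCC(=O)C(C)C | intermediate
10 | (4-methyl-3-oxopentyl)zinc (3R)-3,6-dimethyl-3-(4-methyl-3-oxopentyl)cyclohepta-1,5-dien-1-olate (zinc enolate) | CC(C)C(=O)CC[C@]1(C)CC=C(C)CC(O[Zn]CCC(=O)C(C)C)=C1 | intermediate
11 | (1R,4R,5R)-4-hydroxy-5αH-dauc-8-en-6-one | CC(C)[C@]1(O)CC[C@]2(C)CC=C(C)CC(=O)[C@H]21 | intermediate
12 | 4-(benzyloxy)benzaldehyde | O=Cc1ccc(OCc2ccccc2)cc1 | starting material
13 | (1R,4R,5S,6S)-6-hydroxydauc-8-en-4-yl 4-(benzyloxy)benzoate | CC(C)[C@]1(OC(=O)c2ccc(OCc3ccccc3)cc2)CC[C@]2(C)CC=C(C)C[C@H](O)[C@H]21 | intermediate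
14 | (1R,4R,5S,6S,8R,9S)-8,9-epoxy-6-hydroxydaucan-4-yl 4-(benzyloxy)benzoate | CC(C)[C@]1(OC(=O)c2ccc(OCc3ccccc3)cc2)CC[C@]2(C)C[C@@H]3O[C@]3(C)C[C@H](O)[C@H]21 | intermediate
15 | (1R,4R,5S,6S,8R,9S)-8,9-epoxy-6-hydroxydaucan-4-yl 4-hydroxybenzoate | CC(C)[C@]1(OC(=O)c2ccc(O)cc2)CC[C@]2(C)C[C@@H]3O[C@]3(C)C[C@H](O)[C@H]21 | target

**Step count and risks**

Total step count: 9. Longest linear sequence: 8 steps (steps 1 to 4 and 6 to 9; step 5 is a one-step branch).

Steps most likely to fail:

1. Step 6 (proposed new method). The chelated homoenolate may not transfer to the hindered β,β-disubstituted enone, the enantiofacial selectivity may be low, or a kinetically formed cis-fused aldolate may fail to equilibrate. The fallback sets out from 6 and separates the two bond formations with known chemistry. Commercial 4-methylpent-1-en-3-ol would be silylated (TBSCl, imidazole) to tert-butyldimethyl[(4-methylpent-1-en-3-yl)oxy]silane F1. Hydrozirconation of F1 with Cp2Zr(H)Cl and the known copper–phosphoramidite-catalysed asymmetric conjugate addition of the alkylzirconocene to 6 (CuCl, AgNTf2, chiral phosphoramidite, Et2O), a reaction type with precedent for quaternary centres on 3-methylcycloalkenones, should give (3R)-3-{3-[(tert-butyldimethylsilyl)oxy]-4-methylpentyl}-3,6-dimethylcyclohept-5-en-1-one F2. Aqueous HF in MeCN should give (3R)-3-(3-hydroxy-4-methylpentyl)-3,6-dimethylcyclohept-5-en-1-one F3, and Dess–Martin periodinane the 1,6-diketone (3R)-3,6-dimethyl-3-(4-methyl-3-oxopentyl)cyclohept-5-en-1-one F4. An equilibrating intramolecular aldol addition (catalytic KOtBu, t-BuOH/THF, 0 °C) would then close ring A and come back to the route at 11.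

2. Step 7. Hemiacetal formation at the hindered tertiary hydroxyl with an electron-rich aldehyde may be slow, the samarium centre may induce retro-aldol cleavage, and the acyl group may migrate from O4 to the secondary O6. The fallback sets out from 11. Evans–Saksena reduction (Me4NBH(OAc)3, MeCN/AcOH, −20 °C; hydride delivered from the boron bound to O4 to the β-face of C6) should give (1R,4R,5S,6S)-dauc-8-ene-4,6-diol F5. TESCl/imidazole should silylate only the secondary hydroxyl to give (1R,4R,5S,6S)-6-(triethylsilyloxy)dauc-8-en-4-ol F6. Deprotonation of the tertiary alcohol with KN(SiMe3)2 and acylation with 4-(benzyloxy)benzoyl chloride (THF, −78 → 0 °C) should give (1R,4R,5S,6S)-6-(triethylsilyloxy)dauc-8-en-4-yl 4-(benzyloxy)benzoate F7. HF·pyridine in THF would remove the silyl group and come back to the route at 13.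

3. Step 4. Cleavage of the robust TBS cyclopropyl ether by FeCl3 may be sluggish, and the skipped alkene may migrate into conjugation during the elimination. The fallback sets out from 3 and replaces the radical ring expansion by a carbene-based one. Dibromocarbene (CHBr3, KOtBu, pentane, −20 °C) should add to the silyl enol ether to give tert-butyl[(7,7-dibromo-3,6-dimethylbicyclo[4.1.0]hept-3-en-1-yl)oxy]dimethylsilane F8. Thermal electrocyclic opening of the dibromocyclopropane with loss of the silyl group (toluene, 110 °C) should give 2-bromo-3,6-dimethylcyclohepta-2,5-dien-1-one F9. Hydrodebromination with Bu3SnH and Pd(PPh3)4 would come back to the route at 6.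

Further compounds
F1 | step 6 | racemic tert-butyldimethyl[(4-methylpent-1-en-3-yl)oxy]silane | C=CC(O[Si](C)(C)C(C)(C)C)C(C)C
F2 | step 6 | (3R)-3-{3-[(tert-butyldimethylsilyl)oxy]-4-methylpentyl}-3,6-dimethylcyclohept-5-en-1-one (both epimers at the silyloxy carbon) | CC(C)C(O[Si](C)(C)C(C)(C)C)CC[C@]1(C)CC=C(C)CC(=O)C1
F3 | step 6 | (3R)-3-(3-hydroxy-4-methylpentyl)-3,6-dimethylcyclohept-5-en-1-one | CC(C)C(O)CC[C@]1(C)CC=C(C)CC(=O)C1
F4 | step 6 | (3R)-3,6-dimethyl-3-(4-methyl-3-oxopentyl)cyclohept-5-en-1-one | CC(C)C(=O)CC[C@]1(C)CC=C(C)CC(=O)C1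
F5 | step 7 | (1R,4R,5S,6S)-dauc-8-ene-4,6-diol | CC(C)[C@]1(O)CC[C@]2(C)CC=C(C)C[C@H](O)[C@H]21
F6 | step 7 | (1R,4R,5S,6S)-6-(triethylsilyloxy)dauc-8-en-4-ol | CC(C)[C@]1(O)CC[C@]2(C)CC=C(C)C[C@H](O[Si](CC)(CC)CC)[C@H]21
F7 | step 7 | (1R,4R,5S,6S)-6-(triethylsilyloxy)dauc-8-en-4-yl 4-(benzyloxy)benzoate | CC(C)[C@]1(OC(=O)c2ccc(OCc3ccccc3)cc2)CC[C@]2(C)CC=C(C)C[C@H](O[Si](CC)(CC)CC)[C@H]21
F8 | step 4 | racemic tert-butyl[(7,7-dibromo-3,6-dimethylbicyclo[4.1.0]hept-3-en-1-yl)oxy]dimethylsilane | CC1=CCC2(C)C(Br)(Br)C2(C1)O[Si](C)(C)C(C)(C)C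
F9 | step 4 | 2-bromo-3,6-dimethylcyclohepta-2,5-dien-1-one | CC1=CCC(C)=C(Br)C(=O)C1
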